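The vessel is a closed, stirred flask held at constant temperature, in which substrate in the first phase is to become target with a reagent charged in a second phase.

in all of them: substrate 45 mM
- Sunday's: reagent in the second phase 50 mM; protic impurity 1.5 mM; run made earlier
- gamma: reagent in the second phase 50.0 mM; protic impurity 2.25 mM; time 25 d; volume of the second phase over the first 0.25
- theta: reagent in the second phase 100 mM; protic impurity 2.25 mM; time 25 d; volume of the second phase over the first 0.25
- beta: reagent in the second phase 200 mM; protic impurity 2.25 mM; time 25 d; volume of the second phase over the first 0.25
- delta: reagent in the second phase 400 mM; protic impurity 2.25 mM; time 25 d; volume of the second phase over the first 0.25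

Sunday's run (percent of the substrate charged)

| time / d | target / % | substrate / % |
|---|---|---|
| 0.833 | 6.7 | 45.1 |
| 2.00 | 10.3 | 26.8 |
| 4.00 | 12.9 | 23.0 |
| 6.00 | 16.0 | 18.9 |
| 8.00 | 19.1 | 19.4 |

(each reading ± 1 percentage point)

- in the second phase: reagent in the second phase; everything else is in the first
- charges count per volume of the first phase; a concentration in a rate is the amount of a species over the volume of its own phase; every rate counts per litre of the first phase
- the earlier runs hold the two phases in the same ratio of volumes as the flask asked about
- "hardly changes" means that all values lie within two and a half points (for a concentration: within two and a half percent of the largest)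
- no earlier run changes the charge of protic impurity; that part of a forecast is a guess

- amount of target at the end, in percent of the substrate charged for gamma, theta, beta, delta, in this order
- how the row runs (hardly changes / falls all the way / rises, then falls / falls, then rises / rises all the way)

In Sunday's run the substrate fell to 26.8% by 2.00 d and then much more slowly, reading 19.4% at 8.00 d, while target read 10.3% at 2.00 d and went on rising. I therefore took the substrate to be exchanging quickly with an unseen reservoir, treated that exchange as equilibrated, and reckoned with what it left free. At 2.00 d I counted everything that was not target as pool and read 29.9% as the free share, [substrate] over [substrate] plus [reservoir].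

I then built the flask up one process at a time. Taken at that free share, the substrate reading at 8.00 d meant a pool lost of 35.1% of the charge. Dividing that by the time integral of the substrate, 2.32 d, gave a pseudo-first-order constant of 0.151 d⁻¹. With the main step alone, gamma would reach 97.7% target at 25 d. Adding the reservoir, the pool reacts through its free share, at 0.0451 d⁻¹, and the figure drops to 67.6%.

The last process came from the balance. Target at 8.00 d read below the pool lost, so I counted 16.0% as gone beyond target. Over the time integral of target, 0.999 d, this is a loss constant of 0.160 d⁻¹, a rough reading given the scatter. This loss constant is larger than the feed constant of the pool, and my consecutive reckoning gave gamma 12.0%. Taking the feed as proportional to the reagent charge, keeping the free share and setting the guessed impurity aside, I reckoned 11.2% for theta, 6.47% for beta and 3.27% for delta, so my own row fell at each step.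

The forecast gave 38%, 17%, 8% and 4%, a row that falls all the way, holding that "the reagent seems to take substrate away rather than make target". The flasks gave 12.7%, 16.1%, 13.4% and 9.50%: the row rises, then falls, turning at 100 mM.

    reagent in the reaction phase ⇌ reagent in the second phase, rate k1*([reagent in the reaction phase] - [reagent in the second phase]/K1) per volume of the first phase (partition coefficient = 21.0, kL = 0.00256 min⁻¹)
    substrate + reagent in the reaction phase → target (k = 0.0160 M⁻¹ min⁻¹)
    substrate ⇌ dormant form (K = 2.50, k = 7.10 × 10⁻⁴ min⁻¹)
    target → over-reaction product (k = 7.94 × 10⁻⁵ min⁻¹)
    reagent in the reaction phase + protic impurity → quenched reagent (k = 1.50 M⁻¹ min⁻¹)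

In gamma, the half-life of target by its conversion into over-reaction product alone, 6.1 d, is short against the 25 d of the run. At 3.05 d gamma still made target 2.33 times faster than it used it up, and by 25.0 d over-reaction product stood at 42.6% against 12.7% target. The reservoir was the dormant form: my free share of 29.9%, applied to substrate plus dormant form in gamma at 25.0 d, gives 13.4% substrate where gamma held 12.3%. Applied in the same way to delta at 12.5 d, it gives 1.35% substrate where delta held 0.732%.

(The data are calculated for an exercise; scatter was added.)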